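The readings are simulated with made-up constants.

If each unit of product costs one unit of protonated nucleophile, noon, with 1.5 M of electrophile against 0.440 M, keeps a leftover of at least 70.7 % of its electrophile unreacted.

| setting | ochre | amber | dusk | noon |
|---|---|---|---|---|
| electrophile | 0.25 M | 0.94 M | 0.40 M | 1.5 M |
| free base | 0.60 M | 0.60 M | 0.600 M | 0.600 M |
| protonated nucleophile | 0.44 M | 0.44 M | 0.440 M | 0.440 M |
| scavenger | 0.32 M | 0.32 M | 0.320 M | 0.320 M |
| temperature | 35 °C | 50 °C | 40 °C | 60 °C |
| remark | run made earlier | run made earlier |  |  |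
| time |  |  | 40 min | 40 min |

| run | time / min | product / % | electrophile / % |
|---|---|---|---|
| ochre | 2.00 | 0 | 99.5 |
| ochre | 5.00 | 0.9 | 99.5 |
| ochre | 10.0 | 2.1 | 98.0 |
| ochre | 15.0 | 3.6 | 96.5 |
| ochre | 20.0 | 4.9 | 95.0 |
| ochre | 30.0 | 8.5 | 91.3 |
| amber | 3.00 | 3.4 | 96.6 |
| amber | 6.00 | 6.9 | 93.0 |
| amber | 10.0 | 11.4 | 88.8 |
| amber | 12.0 | 13.6 | 86.4 |
| amber | 15.0 | 15.6 | 84.1 |
| amber | 20.0 | 19.3 | 80.3 |

(scatter of a reading: 0.3 percentage points)

- the flask that ends with the higher amount of product, in percent of the electrophile charged, or "neither" when 2 percentage points or less lies between them (dusk / noon / neither)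
- final product, as a percentage of the electrophile charged, in dusk
- final product, as a percentage of the electrophile charged, in noon



Two numbers do not seem to go together. Amber's opening 3.4 % in 3.00 min, carried on at that pace for 40 min, gives 45.3 %, and noon is hotter. Yet for noon the ceiling C, 29.3 %, is lower; C is the charge of protonated nucleophile over the charge of electrophile, read as a percentage of the electrophile charged.

We take equal charges, C of one, as the zero of the scale. Dusk lies above it at 110 %, and noon lies below it, with protonated nucleophile as its limiting reagent. The contradiction clears: pace says how soon, and C says how far the product of noon can go on one unit per unit. At amber's pace, noon meets C in 25.9 min, sooner than 40 min, so we expect noon near C. Ochre's last pace over 40 min gives dusk 14.4 %, far under its ceiling, and dusk is warmer, so we expect somewhat more. Our call is noon.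

The forecast also calls noon, with 23 % (17 % to 30 %) for dusk and 27 % (23 % to 30 %) for noon, on the ground: “The 0.44 M nucleophile probably limits yield, capping noon near 29% (0.44/1.5).”

The flasks give 19.8 % in dusk and 27.2 % in noon, so noon ends higher.

    nucleophile + acid set free ⇌ protonated nucleophile, settled at all times (K = 910 M⁻¹, ΔH = −76.0 kJ mol⁻¹)
    electrophile + nucleophile → acid set free + product (k = 9.88 × 10⁻⁴ M⁻¹ s⁻¹, Ea = 78.0 kJ mol⁻¹)
    acid set free + free base ⇌ salt of the base (K = 1200 M⁻¹, k = 0.0599 M⁻¹ s⁻¹, Ea = 42.0 kJ mol⁻¹, ΔH = −29.0 kJ mol⁻¹)
    acid set free + scavenger → scavenged by-product (k = 0.00352 M⁻¹ s⁻¹, Ea = 48.0 kJ mol⁻¹)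
    acid set free + free base ⇌ idle adduct, settled at all times (K = 2.30 M⁻¹, ΔH = −18.0 kJ mol⁻¹)
    (constants at 40 °C)

Noon ends under C, and its early minutes are the ones to watch: the product step had half its turnover up to 40 min behind it by 5.74 min, and at 20.0 min product stood at 23.6 % with free base at 4.24 % of its charge. The loss of acid set free to scavenger came later in noon, half its turnover up to 40 min by 19.4 min, and at 40.0 min scavenger stood at 38.3 % of its charge and protonated nucleophile at 6.35 % of its charge, while product had gained 3.6 percentage points since 20.0 min.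

The neighbour of noon charged with 0.60 M of electrophile has C of 73.3 %, which leaves at least 26.7 % of its electrophile over. Computed, it holds 56.1 % product and 43.9 % electrophile at 40.0 min.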